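Everything rests on opening ring C of the taxifolin half at O1–C8a and C4–C4a. Ring A of that half is then an aryne (C4a≡C8a) that already carries the epicatechin unit at C8, and the O1–C2–C3–C4 chain is a chiral β-hydroxy lactone with both stereocentres in place. In one operation the hydroxyl adds to C8a and the aryl anion at C4a is acylated by the lactone carbonyl, closing the chromanone. The step exploits the ortho pairing of O1 and the C4 carbonyl on C8a/C4a and the C5 oxygen, which polarises the aryne so that oxygen enters beside the C8 interflavan carbon. The precursors are an ortho-silylaryl triflate and a glycolate aldol adduct.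

Key step: step 8

Remark: flavonoid numbering is used for each half; "ring D" is the phloroglucinol ring that becomes ring A of the taxifolin half. The target is read as (−)-epicatechin-(4β→8)-(2R,3R)-taxifolin: upper unit 2,3-cis and 3,4-trans, lower unit 2,3-trans.

Assumption: the enantiopure butane-2,3-diacetal of glycolic acid used in step 7 is taken as a purchasable reagent.

**Step 1**
Reactants: 1 (−)-epicatechin; 2 benzyl bromide
Product: 3 3,5,7,3',4'-penta-O-benzyl-(−)-epicatechin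
Conditions: NaH, BnBr, DMF, −40 °C to rt
Reagents that add atoms: benzyl bromide, BrCc1ccccc1
Why: Williamson etherification of the four phenols and the C3 alcohol; fast alkylation of the 4'-phenoxide at low temperature should outrun base-induced C2 epimerisation, so both stereocentres of 1 are kept.

**Step 2**
Reactants: 3 penta-O-benzylepicatechin; 4 2-ethoxyethanol
Product: 5 4β-(2-ethoxyethoxy)-3,5,7,3',4'-penta-O-benzylepicatechin
Conditions: DDQ, 2-ethoxyethanol, CH2Cl2, rt
Reagents that add atoms: 2-ethoxyethanol, CCOCCO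
Why: DDQ benzylic oxidation: hydride abstraction from C4, activated by the 5,7-dioxygenated ring A, gives a quinone-methide-type cation that the alcohol traps anti to the C3 benzyloxy group; this centre is planarised again in step 3.

**Step 3**
Reactants: 5 4β-(2-ethoxyethoxy) ether; 6 3,5-bis(benzyloxy)phenol
Product: 7 2-(3,5,7,3',4'-penta-O-benzylepicatechin-4β-yl)-3,5-bis(benzyloxy)phenol
Conditions: Me3SiOTf (cat.), excess 6, CH2Cl2, −78 to −40 °C
Reagents that add atoms: 3,5-bis(benzyloxy)phenol, Oc1cc(OCc2ccccc2)cc(OCc2ccccc2)c1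
Why: Lewis-acid Friedel–Crafts arylation of the C4 flavanyl cation, the reaction type of 4→8 flavan couplings; the phenol should react ortho to its hydroxyl (the position between the two benzyloxy groups is more hindered, and any 4-aryloxy adduct returns to the ortho carbon by O→C migration) and anti to the cis C2 aryl and C3 benzyloxy groups, which sets C4 as 4β (3,4-trans).

**Step 4**
Reactants: 7 phenol; 8 isopropyl isocyanate
Product: 9 N-isopropylcarbamate of 7
Conditions: i-PrNCO, Et3N (cat.), CH2Cl2, rt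
Reagents that add atoms: isopropyl isocyanate, CC(C)N=C=O
Why: base-catalysed addition of the phenol to the isocyanate gives the secondary carbamate that directs the metalation of step 5 and can be removed under mild conditions in step 6.

**Step 5**
Reactants: 9 carbamate; 10 tert-butyldimethylsilyl triflate (transient N-protection); 11 chlorotrimethylsilane
Product: 15 ortho-trimethylsilyl carbamate (Me3Si on ring D between the carbamate oxygen and a benzyloxy group), via N-silyl carbamate 12 (not isolated), via aryllithium 13 (not isolated), via bis-silylated carbamate 14 (not isolated)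
Conditions: Me3CSiMe2OTf, TMEDA, Et2O/THF, 0 °C to rt; n-BuLi, TMEDA, −78 °C; Me3SiCl, −78 °C to rt; aq NaHSO4
Reagents that add atoms: chlorotrimethylsilane, C[Si](C)(C)Cl
Why: directed ortho-metalation: after in-situ N-silylation the carbamate directs n-BuLi to the only ortho C–H, which the adjacent benzyloxy group acidifies further, and Me3SiCl traps the aryllithium at −78 °C before an anionic ortho-Fries shift or benzylic deprotonation should compete; the N–Si bond is lost on work-up.

**Step 6**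
Reactants: 15 ortho-silyl carbamate; 16 N-phenylbis(trifluoromethanesulfonimide)
Product: 18 2-(penta-O-benzylepicatechin-4β-yl)-3,5-bis(benzyloxy)-6-(trimethylsilyl)phenyl triflate, via ortho-silylphenol 17 (not isolated)
Conditions: DBU, Et2NH, MeCN, 40 °C; then PhNTf2, rt
Reagents that add atoms: N-phenylbis(trifluoromethanesulfonimide), FC(F)(F)S(=O)(=O)N(c1ccccc1)S(=O)(=O)C(F)(F)F
Why: E1cB cleavage of the N–H carbamate by DBU (the isocyanate is scavenged by Et2NH as a urea) frees the phenoxide, which PhNTf2 sulfonylates to the ortho-silylaryl triflate.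

**Step 7**
Reactants: 19 (5S,6S)-5,6-dimethoxy-5,6-dimethyl-1,4-dioxan-2-one; 20 3,4-bis(benzyloxy)benzaldehyde
Product: 21 (3R,5S,6S)-3-[(R)-[3,4-bis(benzyloxy)phenyl](hydroxy)methyl]-5,6-dimethoxy-5,6-dimethyl-1,4-dioxan-2-one
Conditions: LiN(SiMe3)2, THF, −78 °C; 20; AcOH quench at −78 °C
Reagents that add atoms: 3,4-bis(benzyloxy)benzaldehyde, O=Cc1ccc(OCc2ccccc2)c(OCc2ccccc2)c1
Why: lithium enolate aldol addition of a conformationally locked glycolate: the ring-bound (E)-enolate should react through a Zimmerman–Traxler chair on the face anti to the axial C5 methoxy group, giving the 3R centre and the anti (R) carbinol, with the β-hydroxyl free and the α-oxygen masked in the ring.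

**Step 8**
Reactants: 18 ortho-silylaryl triflate; 21 β-hydroxy lactone
Product: 24 3,5,7,3',4'-penta-O-benzylepicatechin-(4β→8)-5,7,3',4'-tetra-O-benzyl-(2R,3R)-taxifolin, via aryne 22 (not isolated), via keto ketal 23 (not isolated)
Conditions: CsF (4 equiv), 21 (2 equiv), THF, 65 °C; then 1 M aq HCl, THF, 25 °C
Reagents that add atoms: none
Why: Proposed new method: fluoride removes the silyl group of 18 and expels triflate to give aryne 22, the fluoride-activated secondary hydroxyl of 21 adds to C8a, and the C4a aryl anion so formed attacks the lactone carbonyl, whose ring oxygen leaves as a hemiketal alkoxide that loses methoxide to give keto ketal 23; aqueous acid then hydrolyses this mixed ketal to the free 3-hydroxyl. The closest known reaction type is the fluoride-induced annulation of ortho-silylaryl triflates with salicylate esters to xanthones, here transferred to an aliphatic β-hydroxy lactone so that a chromanone results. Ring C of the taxifolin half closes by an intermolecular O–aryl addition followed by a 6-exo-trig acyl substitution. No stereocentre is formed: C2 and C3 come from 21 with retention because no bond to either is broken, and 2,3-trans is also the thermodynamic arrangement should C3 enolise. The step needs attack of oxygen at C8a and not at C4a, which the C5 benzyloxy group should secure by inductive polarisation (distortion) of the aryne that places the developing carbanion at C4a next to oxygen, against the steric bias of the C8 flavanyl group. It also needs ring closure to outrun protonation of the aryl anion, which the activated α-alkoxy lactone, THF as a poorly acidic solvent and the excess of 21 should secure.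

**Step 9**
Reactants: 24 nona-O-benzyl dimer
Product: 25 (−)-epicatechin-(4β→8)-(2R,3R)-taxifolin (target)
Conditions: H2 (1 atm), Pd(OH)2/C, THF/MeOH/H2O, rt
Reagents that add atoms: none
Why: hydrogenolysis of all nine benzyl ethers; the hydrogen-bonded, vinylogous-ester-like C4 ketone, the benzylic C2–O bonds and the doubly benzylic C4–C8 bond should survive, as they do under these conditions in flavanonol and procyanidin series.

**Compound list**

1 | (−)-epicatechin, (2R,3R)-2-(3,4-dihydroxyphenyl)chromane-3,5,7-triol | C1c2c(O)cc(O)cc2O[C@H](c2ccc(O)c(O)c2)[C@@H]1O | starting material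
2 | benzyl bromide | BrCc1ccccc1 | starting material
3 | 3,5,7,3',4'-penta-O-benzyl-(−)-epicatechin | C1c2c(OCc3ccccc3)cc(OCc3ccccc3)cc2O[C@H](c2ccc(OCc3ccccc3)c(OCc3ccccc3)c2)[C@@H]1OCc1ccccc1 | intermediate
4 | 2-ethoxyethanol | CCOCCO | starting material
5 | 4β-(2-ethoxyethoxy)-3,5,7,3',4'-penta-O-benzylepicatechin (C4–O trans to C3–O) | CCOCCO[C@H]1c2c(OCc3ccccc3)cc(OCc3ccccc3)cc2O[C@H](c2ccc(OCc3ccccc3)c(OCc3ccccc3)c2)[C@@H]1OCc1ccccc1 | intermediate
6 | 3,5-bis(benzyloxy)phenol | Oc1cc(OCc2ccccc2)cc(OCc2ccccc2)c1 | starting material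
7 | 2-(3,5,7,3',4'-penta-O-benzylepicatechin-4β-yl)-3,5-bis(benzyloxy)phenol (3,4-trans) | Oc1cc(OCc2ccccc2)cc(OCc2ccccc2)c1[C@H]1c2c(OCc3ccccc3)cc(OCc3ccccc3)cc2O[C@H](c2ccc(OCc3ccccc3)c(OCc3ccccc3)c2)[C@@H]1OCc1ccccc1 | intermediate
8 | isopropyl isocyanate | CC(C)N=C=O | starting material
9 | N-isopropylcarbamate of 7 | CC(C)NC(=O)Oc1cc(OCc2ccccc2)cc(OCc2ccccc2)c1[C@H]1c2c(OCc3ccccc3)cc(OCc3ccccc3)cc2O[C@H](c2ccc(OCc3ccccc3)c(OCc3ccccc3)c2)[C@@H]1OCc1ccccc1 | intermediate
10 | tert-butyldimethylsilyl triflate | CC(C)(C)[Si](C)(C)OS(=O)(=O)C(F)(F)F | starting material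
11 | chlorotrimethylsilane | C[Si](C)(C)Cl | starting material
12 | N-(tert-butyldimethylsilyl)-N-isopropylcarbamate of 7 | CC(C)N([Si](C)(C)C(C)(C)C)C(=O)Oc1cc(OCc2ccccc2)cc(OCc2ccccc2)c1[C@H]1c2c(OCc3ccccc3)cc(OCc3ccccc3)cc2O[C@H](c2ccc(OCc3ccccc3)c(OCc3ccccc3)c2)[C@@H]1OCc1ccccc1 | intermediate
13 | 6-lithio derivative of 12 (lithium on ring D between the carbamate oxygen and a benzyloxy group) | CC(C)N([Si](C)(C)C(C)(C)C)C(=O)Oc1c([Li])c(OCc2ccccc2)cc(OCc2ccccc2)c1[C@H]1c2c(OCc3ccccc3)cc(OCc3ccccc3)cc2O[C@H](c2ccc(OCc3ccccc3)c(OCc3ccccc3)c2)[C@@H]1OCc1ccccc1 | intermediate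
14 | 6-(trimethylsilyl) derivative of 12 | CC(C)N([Si](C)(C)C(C)(C)C)C(=O)Oc1c([Si](C)(C)C)c(OCc2ccccc2)cc(OCc2ccccc2)c1[C@H]1c2c(OCc3ccccc3)cc(OCc3ccccc3)cc2O[C@H](c2ccc(OCc3ccccc3)c(OCc3ccccc3)c2)[C@@H]1OCc1ccccc1 | intermediate
15 | 2-(penta-O-benzylepicatechin-4β-yl)-3,5-bis(benzyloxy)-6-(trimethylsilyl)phenyl N-isopropylcarbamate | CC(C)NC(=O)Oc1c([Si](C)(C)C)c(OCc2ccccc2)cc(OCc2ccccc2)c1[C@H]1c2c(OCc3ccccc3)cc(OCc3ccccc3)cc2O[C@H](c2ccc(OCc3ccccc3)c(OCc3ccccc3)c2)[C@@H]1OCc1ccccc1 | intermediate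
16 | N-phenylbis(trifluoromethanesulfonimide) | FC(F)(F)S(=O)(=O)N(c1ccccc1)S(=O)(=O)C(F)(F)F | starting material
17 | 2-(penta-O-benzylepicatechin-4β-yl)-3,5-bis(benzyloxy)-6-(trimethylsilyl)phenol | Oc1c([Si](C)(C)C)c(OCc2ccccc2)cc(OCc2ccccc2)c1[C@H]1c2c(OCc3ccccc3)cc(OCc3ccccc3)cc2O[C@H](c2ccc(OCc3ccccc3)c(OCc3ccccc3)c2)[C@@H]1OCc1ccccc1 | intermediate
18 | 2-(penta-O-benzylepicatechin-4β-yl)-3,5-bis(benzyloxy)-6-(trimethylsilyl)phenyl triflate | FC(F)(F)S(=O)(=O)Oc1c([Si](C)(C)C)c(OCc2ccccc2)cc(OCc2ccccc2)c1[C@H]1c2c(OCc3ccccc3)cc(OCc3ccccc3)cc2O[C@H](c2ccc(OCc3ccccc3)c(OCc3ccccc3)c2)[C@@H]1OCc1ccccc1 | intermediate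
19 | (5S,6S)-5,6-dimethoxy-5,6-dimethyl-1,4-dioxan-2-one | O=C1CO[C@](C)(OC)[C@@](C)(OC)O1 | starting material
20 | 3,4-bis(benzyloxy)benzaldehyde | O=Cc1ccc(OCc2ccccc2)c(OCc2ccccc2)c1 | starting material
21 | (3R,5S,6S)-3-[(R)-[3,4-bis(benzyloxy)phenyl](hydroxy)methyl]-5,6-dimethoxy-5,6-dimethyl-1,4-dioxan-2-one | O=C1[C@@H]([C@H](O)c2ccc(OCc3ccccc3)c(OCc3ccccc3)c2)O[C@](C)(OC)[C@@](C)(OC)O1 | intermediate
22 | 3,5-bis(benzyloxy)-6-(penta-O-benzylepicatechin-4β-yl)benzyne | C1#CC(OCc2ccccc2)=CC(OCc2ccccc2)=C1[C@H]1c2c(OCc3ccccc3)cc(OCc3ccccc3)cc2O[C@H](c2ccc(OCc3ccccc3)c(OCc3ccccc3)c2)[C@@H]1OCc1ccccc1 | intermediate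
23 | 3-O-[(S)-2-methoxy-3-oxobutan-2-yl] ether of 24 | O=C1c2c(OCc5ccccc5)cc(OCc5ccccc5)c([C@H]3c4c(OCc5ccccc5)cc(OCc5ccccc5)cc4O[C@H](c4ccc(OCc5ccccc5)c(OCc5ccccc5)c4)[C@@H]3OCc3ccccc3)c2O[C@H](c2ccc(OCc5ccccc5)c(OCc5ccccc5)c2)[C@H]1O[C@](C)(OC)C(C)=O | intermediate
24 | 3,5,7,3',4'-penta-O-benzylepicatechin-(4β→8)-5,7,3',4'-tetra-O-benzyl-(2R,3R)-taxifolin | O=C1c2c(OCc5ccccc5)cc(OCc5ccccc5)c([C@H]3c4c(OCc5ccccc5)cc(OCc5ccccc5)cc4O[C@H](c4ccc(OCc5ccccc5)c(OCc5ccccc5)c4)[C@@H]3OCc3ccccc3)c2O[C@H](c2ccc(OCc5ccccc5)c(OCc5ccccc5)c2)[C@H]1O | intermediate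
25 | (−)-epicatechin-(4β→8)-(2R,3R)-taxifolin, CNP0210692.1 | O=C1c2c(O)cc(O)c([C@H]3c4c(O)cc(O)cc4O[C@H](c4ccc(O)c(O)c4)[C@@H]3O)c2O[C@H](c2ccc(O)c(O)c2)[C@H]1O | target

**Step count and risks**

Total step count: 9. Longest linear sequence: 8 steps (steps 1–6, 8, 9); step 7 is a one-step side branch.

Steps most likely to fail:

1. Step 8. Oxygen may add at the wrong aryne carbon because of the bulk at C8. The aryl anion may be protonated before it closes ring C. The lactone may suffer retro-aldol cleavage or C3 epimerisation under the basic fluoride conditions. The fallback is the chalcone epoxide route, which uses known reactions only; it sets out from carbamate 9 and aldehyde 20 and comes back at 24. Horner–Wadsworth–Emmons reaction of 20 with diethyl [2-(methoxy(methyl)amino)-2-oxoethyl]phosphonate (NaH, THF) gives the (E)-Weinreb amide F1. Carbamate 9 is N-silylated and lithiated as in step 5 (through 12 and 13), and the aryllithium is acylated with F1 to give the N-silyl chalcone carbamate F2, which loses the N-silyl group on work-up to give the chalcone carbamate F3. Julia–Colonna epoxidation (poly-L-leucine, urea–H2O2, DBU, THF) should give the (αR,βS)-epoxide F4. Et2NH and DBU remove the carbamate to give the hydroxy epoxide F5. Mild acid (p-TsOH, CH2Cl2) then closes ring C by 6-endo attack of the phenol at the benzylic carbon with inversion, which gives the 2,3-trans (2R,3R) arrangement of 24.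

2. Step 5. Deprotonation may occur at a benzylic CH2 (followed by Wittig rearrangement) or between two benzyloxy groups on ring D or ring A, and the carbamoyl group may migrate by an anionic ortho-Fries shift. The fallback replaces deprotonation by halogen–metal exchange; it sets out from phenol 7 and comes back at 18. Amine-directed ortho-bromination of the phenol (N-bromosuccinimide, cat. i-Pr2NH, CH2Cl2, −78 °C) gives the bromophenol F6, and hexamethyldisilazane gives its trimethylsilyl ether F7. n-BuLi (THF, −100 °C) then effects bromine–lithium exchange with a retro-Brook silyl shift from oxygen to carbon, giving the lithium phenoxide of 17, which is quenched with Tf2O to give 18.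

3. Step 3. Substitution may take place at the position of the phenol between its two benzyloxy groups, or twice on the same phenol. The fallback uses a symmetric nucleophile; it sets out from 5 and comes back at 7. Phloroglucinol (benzene-1,3,5-triol), whose three ring positions are equivalent, is coupled with 5 (Me3SiOTf, THF/CH2Cl2, −78 °C) to give the triol F8. K2CO3 and two equivalents of benzyl bromide 2 in DMF then alkylate the unhindered para hydroxyl and one of the two equivalent ortho hydroxyls to give 7.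

**Further compounds**

F1 | step 8 | (E)-3-[3,4-bis(benzyloxy)phenyl]-N-methoxy-N-methylprop-2-enamide | CON(C)C(=O)/C=C/c1ccc(OCc2ccccc2)c(OCc2ccccc2)c1
F2 | step 8 | N-(tert-butyldimethylsilyl) chalcone carbamate (ring D acylated between the carbamate oxygen and a benzyloxy group) | CC(C)N([Si](C)(C)C(C)(C)C)C(=O)Oc1c(C(=O)/C=C/c2ccc(OCc3ccccc3)c(OCc3ccccc3)c2)c(OCc2ccccc2)cc(OCc2ccccc2)c1[C@H]1c2c(OCc3ccccc3)cc(OCc3ccccc3)cc2O[C@H](c2ccc(OCc3ccccc3)c(OCc3ccccc3)c2)[C@@H]1OCc1ccccc1
F3 | step 8 | chalcone N-isopropylcarbamate | CC(C)NC(=O)Oc1c(C(=O)/C=C/c2ccc(OCc3ccccc3)c(OCc3ccccc3)c2)c(OCc2ccccc2)cc(OCc2ccccc2)c1[C@H]1c2c(OCc3ccccc3)cc(OCc3ccccc3)cc2O[C@H](c2ccc(OCc3ccccc3)c(OCc3ccccc3)c2)[C@@H]1OCc1ccccc1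
F4 | step 8 | (αR,βS)-epoxy ketone carbamate | CC(C)NC(=O)Oc1c(C(=O)[C@@H]2O[C@H]2c2ccc(OCc3ccccc3)c(OCc3ccccc3)c2)c(OCc2ccccc2)cc(OCc2ccccc2)c1[C@H]1c2c(OCc3ccccc3)cc(OCc3ccccc3)cc2O[C@H](c2ccc(OCc3ccccc3)c(OCc3ccccc3)c2)[C@@H]1OCc1ccccc1
F5 | step 8 | (αR,βS)-epoxy ketone with free ring D hydroxyl | Oc1c(C(=O)[C@@H]2O[C@H]2c2ccc(OCc3ccccc3)c(OCc3ccccc3)c2)c(OCc2ccccc2)cc(OCc2ccccc2)c1[C@H]1c2c(OCc3ccccc3)cc(OCc3ccccc3)cc2O[C@H](c2ccc(OCc3ccccc3)c(OCc3ccccc3)c2)[C@@H]1OCc1ccccc1
F6 | step 5 | 6-bromo-2-(penta-O-benzylepicatechin-4β-yl)-3,5-bis(benzyloxy)phenol | Oc1c(Br)c(OCc2ccccc2)cc(OCc2ccccc2)c1[C@H]1c2c(OCc3ccccc3)cc(OCc3ccccc3)cc2O[C@H](c2ccc(OCc3ccccc3)c(OCc3ccccc3)c2)[C@@H]1OCc1ccccc1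
F7 | step 5 | trimethylsilyl ether of F6 | C[Si](C)(C)Oc1c(Br)c(OCc2ccccc2)cc(OCc2ccccc2)c1[C@H]1c2c(OCc3ccccc3)cc(OCc3ccccc3)cc2O[C@H](c2ccc(OCc3ccccc3)c(OCc3ccccc3)c2)[C@@H]1OCc1ccccc1
F8 | step 3 | 2-(penta-O-benzylepicatechin-4β-yl)benzene-1,3,5-triol | Oc1cc(O)c([C@H]2c3c(OCc4ccccc4)cc(OCc4ccccc4)cc3O[C@H](c3ccc(OCc4ccccc4)c(OCc4ccccc4)c3)[C@@H]2OCc2ccccc2)c(O)c1
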